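**Retrosynthetic overview**
1. Target ⇐ Yamaguchi esterification of the C8 hydroxyl of the 10-membered lactone 33 with epoxy acid 32, then desilylation; the oxirane is the first ring made (Sharpless epoxidation, side branch).
2. 33 ⇐ open-chain enal/allyl bromide 19: the C6–C7 bond is formed by a chromium-catalysed Nozaki–Hiyama–Kishi-type macrocyclising allylation; the carbocycle closes first and the γ-lactone second, in the same pot.
3. 19 ⇐ dialdehyde 16 (Morita–Baylis–Hillman reaction with methyl acrylate, SN2′ bromination); 16 ⇐ Z-alkenyl iodide 10 + glycidol-derived epoxide 12 (C9–C10).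
4. 10 ⇐ but-2-ynal + methyl senecioate dienolate (asymmetric vinylogous Mukaiyama aldol sets C2; hydroalumination–iodination sets the 1(10)Z alkene).
5. 32 ⇐ crotonaldehyde (α-bromination, reduction, hydroxymethylation, epoxidation, oxidation).

Assumption: ring atoms carry germacrane numbers (C1=C10 Z, C4=C5 E, lactone O on C6, ester O on C8, C11=C13 exocyclic, C14 on C10, C15 on C4); the SMILES then reads (2S,6R,7R,8R) with a (2R,3R)-epoxy acid. Descriptors that change only because a silyl group alters CIP priority are noted where they occur.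

**Route**

Step 1
Reactants: 1 but-2-yn-1-ol
Product: 2 but-2-ynal
Conditions: MnO2 (activated, 10 equiv), CH2Cl2, rt; filtered solution used directly
Reagents that add atoms: none
Why: Activated MnO2 oxidises the propargylic alcohol to the conjugated ynal without over-oxidation (propargylic alcohol oxidation), and no stereocentre is involved.

Step 2
Reactants: 3 methyl 3-methylbut-2-enoate
Product: 4 (1Z)-1-[(tert-butyldimethylsilyl)oxy]-1-methoxy-3-methylbuta-1,3-diene
Conditions: LiN(iPr)2, THF, −78 °C; t-BuMe2SiCl, DMPU, −78 °C → rt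
Reagents that add atoms: tert-butyldimethylsilyl chloride, CC(C)(C)[Si](C)(C)Cl
Why: γ-Deprotonation of the senecioate and O-silylation of the extended enolate give the silyl dienol ether (silyl ketene acetal formation).

Step 3
Reactants: 2 but-2-ynal; 4 silyl dienol ether
Product: 5 methyl (2E,5S)-5-hydroxy-3-methyloct-2-en-6-ynoate
Conditions: SiCl4 (1.1 equiv), (S,S)-binaphthyldiamine-derived bisphosphoramide (5 mol %), iPr2NEt (10 mol %), CH2Cl2, −78 °C; aq. NaHCO3
Reagents that add atoms: none
Why: The phosphoramide-bound trichlorosilyl cation activates the ynal and the dienolate attacks through its γ-carbon on the Si face, giving the E-configured γ-adduct and setting C2 as S (catalytic asymmetric vinylogous Mukaiyama aldol); the face defines the catalyst enantiomer, so the (R,R)-catalyst is taken if the sense proves opposite for this ynal.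

Step 4
Reactants: 5 methyl (2E,5S)-5-hydroxy-3-methyloct-2-en-6-ynoate
Product: 6 (2E,5S)-3-methyloct-2-en-6-yne-1,5-diol
Conditions: iBu2AlH (3.3 equiv), CH2Cl2, −78 °C; Rochelle salt
Reagents that add atoms: none
Why: iBu2AlH reduces the enoate 1,2 to the allylic alcohol and leaves alkyne, alkene and the stereocentre untouched (ester reduction).

Step 5
Reactants: 6 (2E,5S)-3-methyloct-2-en-6-yne-1,5-diol
Product: 8 (2E,5S,6Z)-7-iodo-3-methylocta-2,6-diene-1,5-diol, via vinylalanate 7 (not isolated)
Conditions: NaAlH2(OCH2CH2OCH3)2 (3.5 equiv), THF, 0 °C → rt; then I2, −78 → 0 °C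
Reagents that add atoms: iodine, II
Why: The propargylic alkoxide directs trans-hydroalumination (H to the proximal and Al to the distal alkyne carbon in a five-membered alanate) and iodinolysis with retention gives the (Z)-3-iodoallylic alcohol, which fixes the 1(10)Z geometry (hydroalumination–iodination of a propargylic alcohol).

Step 6
Reactants: 8 (2E,5S,6Z)-7-iodo-3-methylocta-2,6-diene-1,5-diol
Product: 9 (2Z,4S,6E)-2-iodo-6-methyl-8-[(triethylsilyl)oxy]octa-2,6-dien-4-ol
Conditions: Et3SiCl (1.05 equiv), imidazole, CH2Cl2, −78 °C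
Reagents that add atoms: chlorotriethylsilane, CC[Si](Cl)(CC)CC
Why: The unhindered primary allylic hydroxyl is silylated much faster than the flanked secondary one at low temperature (selective silylation).

Step 7
Reactants: 9 (2Z,4S,6E)-2-iodo-6-methyl-8-[(triethylsilyl)oxy]octa-2,6-dien-4-ol
Product: 10 tert-butyl{[(2Z,4S,6E)-2-iodo-6-methyl-8-[(triethylsilyl)oxy]octa-2,6-dien-4-yl]oxy}dimethylsilane
Conditions: t-BuMe2SiOTf, 2,6-lutidine, CH2Cl2, −78 °C
Reagents that add atoms: tert-butyldimethylsilyl trifluoromethanesulfonate, CC(C)(C)[Si](C)(C)OS(=O)(=O)C(F)(F)F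
Why: The silyl triflate caps the hindered secondary allylic alcohol while the primary triethylsilyl ether survives at −78 °C (silyl ether formation).

Step 8
Reactants: 11 (S)-glycidol
Product: 12 (R)-triethyl(oxiran-2-ylmethoxy)silane
Conditions: Et3SiCl, imidazole, CH2Cl2, 0 °C
Reagents that add atoms: chlorotriethylsilane, CC[Si](Cl)(CC)CC
Why: O-Silylation leaves the epoxide and its stereocentre untouched (the descriptor changes from S to R only through CIP priority).

Step 9
Reactants: 10 Z-alkenyl iodide; 12 (R)-triethyl(oxiran-2-ylmethoxy)silane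
Product: 14 (2R,4Z,6S,8E)-6-[(tert-butyldimethylsilyl)oxy]-4,8-dimethyl-1,10-bis[(triethylsilyl)oxy]deca-4,8-dien-2-ol, via alkenyllithium 13 (not isolated)
Conditions: t-BuLi (2.05 equiv), Et2O, −78 °C; then 12 (1.3 equiv), BF3·OEt2, −78 °C
Reagents that add atoms: none
Why: Iodine–lithium exchange proceeds with retention of the Z geometry and the alkenyllithium opens the BF3-activated epoxide at its CH2 terminus (SN2), forming C9–C10 while C8 (R) comes unchanged from glycidol (Lewis-acid-promoted organolithium epoxide opening).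

Step 10
Reactants: 14 homoallylic alcohol
Product: 15 (2R,4Z,6S,8E)-6-[(tert-butyldimethylsilyl)oxy]-4,8-dimethyl-1,2,10-tris[(triethylsilyl)oxy]deca-4,8-diene
Conditions: Et3SiCl, imidazole, DMAP (cat.), CH2Cl2, rt
Reagents that add atoms: chlorotriethylsilane, CC[Si](Cl)(CC)CC
Why: Plain silylation of the remaining secondary alcohol gives a C8 protecting group that can later be removed in the presence of the C2 TBS ether.

Step 11
Reactants: 15 tetrasilyl ether
Product: 16 (2E,5S,6Z,9R)-5-[(tert-butyldimethylsilyl)oxy]-3,7-dimethyl-9-[(triethylsilyl)oxy]deca-2,6-dienedial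
Conditions: (COCl)2, DMSO, CH2Cl2, −78 → −35 °C; Et3N, −78 → 0 °C
Reagents that add atoms: none
Why: Under Swern conditions primary triethylsilyl ethers are cleaved by the chlorosulfonium salt and oxidised in place while secondary TES and TBS ethers survive, so both chain ends become aldehydes in one operation (direct Swern oxidation of primary silyl ethers); the base is added cold to avoid epimerisation at C8.

Step 12
Reactants: 16 dialdehyde; 17 methyl acrylate
Product: 18 methyl (3RS,4R,6Z,8S,10E)-8-[(tert-butyldimethylsilyl)oxy]-3-hydroxy-6,10-dimethyl-2-methylidene-12-oxo-4-[(triethylsilyl)oxy]dodeca-6,10-dienoate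
Conditions: 17 (neat, 15 equiv), DABCO (1 equiv), rt, 3 d
Reagents that add atoms: none
Why: The amine-catalysed Morita–Baylis–Hillman reaction occurs only at the activated α-silyloxy aldehyde because the β,β-disubstituted enal is a very poor acceptor, and the new carbinol centre (a mixture) is erased in the next step.

Step 13
Reactants: 18 Morita–Baylis–Hillman adduct
Product: 19 methyl (2Z,4R,6Z,8S,10E)-2-(bromomethyl)-8-[(tert-butyldimethylsilyl)oxy]-6,10-dimethyl-12-oxo-4-[(triethylsilyl)oxy]dodeca-2,6,10-trienoate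
Conditions: NBS, Me2S, CH2Cl2, 0 °C (premixed); then 18, 0 °C → rt
Reagents that add atoms: N-bromosuccinimide, O=C1CCC(=O)N1Br
Why: The alkoxysulfonium salt is displaced by bromide in SN2′ fashion, which converges both C7 epimers to the thermodynamically preferred (Z)-2-(bromomethyl)enoate (Corey–Kim-type allylic bromination with transposition).

Step 14
Reactants: 19 enal/allyl bromide
Product: 22 (1(10)Z,2S,4E,6R,7S,8R)-2-[(tert-butyldimethylsilyl)oxy]-8-[(triethylsilyl)oxy]germacra-1(10),4,11(13)-trien-12,6-olide (7S only through the priority of O–Si; same spatial arrangement as 7R in the target), via allylchromium species 20 (not isolated), via trimethylsilyl ether 21 (not isolated)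
Conditions: CrCl2 (15 mol %), L1 (18 mol %; L1 = (S,S)-3,6-di-tert-butyl-1,8-bis(4-isopropyl-4,5-dihydrooxazol-2-yl)-9H-carbazole), iPr2NEt (30 mol %), Mn powder (3 equiv), Me3SiCl (1.5 equiv), THF, 0.003 M, slow addition of 19, rt; then aq. citric acid, THF, 0 °C
Reagents that add atoms: none
Why: Proposed new method: a chromium-catalysed, ligand-controlled macrocyclising 2-(methoxycarbonyl)allylation in which two divalent chromium centres reduce the allylic C–Br bond to a ligand-bound allyl trivalent chromium species that equilibrates to the E-crotyl-type form and adds through its γ-carbon (C7) to the Si face of the tethered enal via a chair Zimmerman–Traxler transition state with C5 and C8 equatorial, so that the C6–C7 bond, the 10-membered ring, 6R and the 6,7-anti (trans-lactone) relationship are set together, after which Me3SiCl silylates the chromium alkoxide, zerovalent manganese returns trivalent to divalent chromium and the γ-hydroxy ester freed on acidic work-up lactonises; the closest known reactions are the Nozaki–Hiyama–Kishi allylation, its catalytic asymmetric intermolecular 2-(alkoxycarbonyl)allylation and stoichiometric CrCl2 Barbier macrocyclisations of germacranolide precursors, whereas a catalytic, catalyst-controlled ring closure with a γ-substituted 2-(bromomethyl)enoate has not been shown (the ligand antipode matched to the C8 centre is assumed to be S,S).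

Step 15
Reactants: 23 (E)-but-2-enal
Product: 25 (Z)-2-bromobut-2-enal, via 2,3-dibromobutanal 24 (not isolated)
Conditions: Br2, CH2Cl2, 0 °C; then Et3N, 0 °C → rt
Reagents that add atoms: bromine, BrBr
Why: Addition of bromine followed by E2 loss of HBr through the acidic α-hydrogen gives the conjugated α-bromo enal with the methyl group trans to the formyl group (bromination–dehydrobromination).

Step 16
Reactants: 25 (Z)-2-bromobut-2-enal
Product: 26 (Z)-2-bromobut-2-en-1-ol
Conditions: NaBH4, CeCl3·7H2O, MeOH, 0 °C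
Reagents that add atoms: none
Why: Luche conditions give clean 1,2-reduction of the enal without touching the C–Br bond or the alkene geometry (Luche reduction).

Step 17
Reactants: 26 (Z)-2-bromobut-2-en-1-ol
Product: 27 (Z)-[(2-bromobut-2-en-1-yl)oxy](tert-butyl)dimethylsilane
Conditions: t-BuMe2SiCl, imidazole, CH2Cl2, rt
Reagents that add atoms: tert-butyldimethylsilyl chloride, CC(C)(C)[Si](C)(C)Cl
Why: Standard silylation installs the group that later distinguishes the two CH2O arms.

Step 18
Reactants: 27 Z-bromoalkene silyl ether; 28 formaldehyde (cracked from paraformaldehyde)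
Product: 30 (E)-2-{[(tert-butyldimethylsilyl)oxy]methyl}but-2-en-1-ol, via alkenyllithium 29 (not isolated)
Conditions: t-BuLi (2.05 equiv), Et2O, −78 °C; then CH2O (gas), −78 → 0 °C
Reagents that add atoms: none
Why: Bromine–lithium exchange occurs with retention and the alkenyllithium adds to formaldehyde, which places the new free CH2OH cis to the methyl group (halogen–metal exchange and hydroxymethylation).

Step 19
Reactants: 30 (E)-2-{[(tert-butyldimethylsilyl)oxy]methyl}but-2-en-1-ol
Product: 31 [(2R,3R)-2-{[(tert-butyldimethylsilyl)oxy]methyl}-3-methyloxiran-2-yl]methanol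
Conditions: Ti(OiPr)4 (10 mol %), L-(+)-diethyl tartrate (12 mol %), t-BuOOH, 4 Å MS, CH2Cl2, −20 °C
Reagents that add atoms: tert-butyl hydroperoxide, CC(C)(C)OO
Why: In the Sharpless asymmetric epoxidation the only free allylic hydroxyl binds the titanium tartrate and L-(+)-tartrate delivers oxygen to the face that gives (2R,3R), while the alkene geometry (methyl cis to CH2OH) is transferred stereospecifically.

Step 20
Reactants: 31 epoxy alcohol
Product: 32 (2R,3R)-2-{[(tert-butyldimethylsilyl)oxy]methyl}-3-methyloxirane-2-carboxylic acid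
Conditions: TEMPO (20 mol %), PhI(OAc)2 (2.2 equiv), MeCN–H2O, rt; used crude
Reagents that add atoms: water, O
Why: The oxoammonium cycle oxidises the primary alcohol through the aldehyde hydrate to the acid under near-neutral conditions that spare the epoxide and the TBS ether (TEMPO/iodobenzene diacetate oxidation), so the acid carbon ends up cis to the methyl group as in the target.

Step 21
Reactants: 22 protected lactone
Product: 33 (1(10)Z,2S,4E,6R,7R,8R)-2-[(tert-butyldimethylsilyl)oxy]-8-hydroxygermacra-1(10),4,11(13)-trien-12,6-olide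
Conditions: HF·pyridine, pyridine, THF, 0 °C
Reagents that add atoms: none
Why: Buffered HF·pyridine cleaves the secondary triethylsilyl ether much faster than the allylic TBS ether and is acidic enough to avoid Michael addition or translactonisation (selective desilylation).

Step 22
Reactants: 33 C8 alcohol; 32 epoxy acid
Product: 35 (1(10)Z,2S,4E,6R,7R,8R)-2-[(tert-butyldimethylsilyl)oxy]germacra-1(10),4,11(13)-trien-12,6-olid-8-yl (2R,3R)-2-{[(tert-butyldimethylsilyl)oxy]methyl}-3-methyloxirane-2-carboxylate, via mixed anhydride 34 (not isolated)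
Conditions: 32 (3 equiv), 2,4,6-Cl3C6H2COCl, Et3N, THF, rt; then 33, DMAP, toluene, rt
Reagents that add atoms: none
Why: In the Yamaguchi esterification DMAP transfers the epoxy acyl group from the mixed anhydride to the hindered C8 alcohol, and the quaternary α-carbon of the acid cannot epimerise.

Step 23
Reactants: 35 bis-silyl ether
Product: 36 target, (1(10)Z,2S,4E,6R,7R,8R)-2-hydroxygermacra-1(10),4,11(13)-trien-12,6-olid-8-yl (2R,3R)-2-(hydroxymethyl)-3-methyloxirane-2-carboxylate
Conditions: Bu4NF, AcOH (1:1), THF, 0 °C → rt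
Reagents that add atoms: none
Why: Acetic-acid-buffered fluoride removes both TBS ethers without opening the epoxide, adding to the α-methylene lactone or moving the lactone to O8 (fluoride desilylation).

**Compound list**
1 | but-2-yn-1-ol | CC#CCO | starting material
2 | but-2-ynal | CC#CC=O | intermediate
3 | methyl 3-methylbut-2-enoate | CC(C)=CC(=O)OC | starting material
4 | (1Z)-1-[(tert-butyldimethylsilyl)oxy]-1-methoxy-3-methylbuta-1,3-diene | C=C(C)/C=C(/OC)O[Si](C)(C)C(C)(C)C | intermediate
5 | methyl (2E,5S)-5-hydroxy-3-methyloct-2-en-6-ynoate | CC#C[C@@H](O)C/C(C)=C/C(=O)OC | intermediate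
6 | (2E,5S)-3-methyloct-2-en-6-yne-1,5-diol | CC#C[C@@H](O)C/C(C)=C/CO | intermediate
7 | cyclic vinylalanate from 6 (disodium salt, not isolated) | CC1=C[C@H](C/C(C)=C/C[O-])O[Al-]1(OCCOC)OCCOC.[Na+].[Na+] | intermediate
8 | (2E,5S,6Z)-7-iodo-3-methylocta-2,6-diene-1,5-diol | C/C(I)=C/[C@@H](O)C/C(C)=C/CO | intermediate
9 | (2Z,4S,6E)-2-iodo-6-methyl-8-[(triethylsilyl)oxy]octa-2,6-dien-4-ol | C/C(I)=C/[C@@H](O)C/C(C)=C/CO[Si](CC)(CC)CC | intermediate
10 | tert-butyl{[(2Z,4S,6E)-2-iodo-6-methyl-8-[(triethylsilyl)oxy]octa-2,6-dien-4-yl]oxy}dimethylsilane | C/C(I)=C/[C@@H](O[Si](C)(C)C(C)(C)C)C/C(C)=C/CO[Si](CC)(CC)CC | intermediate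
11 | (S)-glycidol, (2S)-oxiran-2-ylmethanol | OC[C@H]1CO1 | starting material
12 | (R)-triethyl(oxiran-2-ylmethoxy)silane | CC[Si](CC)(CC)OC[C@H]1CO1 | intermediate
13 | Z-alkenyllithium from 10 (not isolated) | C/C([Li])=C/[C@@H](O[Si](C)(C)C(C)(C)C)C/C(C)=C/CO[Si](CC)(CC)CC | intermediate
14 | (2R,4Z,6S,8E)-6-[(tert-butyldimethylsilyl)oxy]-4,8-dimethyl-1,10-bis[(triethylsilyl)oxy]deca-4,8-dien-2-ol | CC[Si](CC)(CC)OC[C@H](O)C/C(C)=C\[C@@H](O[Si](C)(C)C(C)(C)C)C/C(C)=C/CO[Si](CC)(CC)CC | intermediate
15 | (2R,4Z,6S,8E)-6-[(tert-butyldimethylsilyl)oxy]-4,8-dimethyl-1,2,10-tris[(triethylsilyl)oxy]deca-4,8-diene | CC[Si](CC)(CC)OC[C@H](O[Si](CC)(CC)CC)C/C(C)=C\[C@@H](O[Si](C)(C)C(C)(C)C)C/C(C)=C/CO[Si](CC)(CC)CC | intermediate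
16 | (2E,5S,6Z,9R)-5-[(tert-butyldimethylsilyl)oxy]-3,7-dimethyl-9-[(triethylsilyl)oxy]deca-2,6-dienedial | O=C[C@H](O[Si](CC)(CC)CC)C/C(C)=C\[C@@H](O[Si](C)(C)C(C)(C)C)C/C(C)=C/C=O | intermediate
17 | methyl acrylate | C=CC(=O)OC | starting material
18 | methyl (3RS,4R,6Z,8S,10E)-8-[(tert-butyldimethylsilyl)oxy]-3-hydroxy-6,10-dimethyl-2-methylidene-12-oxo-4-[(triethylsilyl)oxy]dodeca-6,10-dienoate | C=C(C(=O)OC)C(O)[C@H](O[Si](CC)(CC)CC)C/C(C)=C\[C@@H](O[Si](C)(C)C(C)(C)C)C/C(C)=C/C=O | intermediate
19 | methyl (2Z,4R,6Z,8S,10E)-2-(bromomethyl)-8-[(tert-butyldimethylsilyl)oxy]-6,10-dimethyl-12-oxo-4-[(triethylsilyl)oxy]dodeca-2,6,10-trienoate | BrC/C(C(=O)OC)=C\[C@H](O[Si](CC)(CC)CC)C/C(C)=C\[C@@H](O[Si](C)(C)C(C)(C)C)C/C(C)=C/C=O | intermediate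
20 | allyl trivalent chromium species from 19 (chiral ligand and solvent on chromium omitted, not isolated) | Cl[Cr](Cl)C/C(C(=O)OC)=C\[C@H](O[Si](CC)(CC)CC)C/C(C)=C\[C@@H](O[Si](C)(C)C(C)(C)C)C/C(C)=C/C=O | intermediate
21 | methyl (1(10)Z,2S,4E,6R,7R,8R)-2-[(tert-butyldimethylsilyl)oxy]-8-[(triethylsilyl)oxy]-6-[(trimethylsilyl)oxy]germacra-1(10),4,11(13)-trien-12-oate (not isolated) | C=C(C(=O)OC)[C@H]1[C@H](O[Si](C)(C)C)/C=C(\C)C[C@H](O[Si](C)(C)C(C)(C)C)/C=C(/C)C[C@H]1O[Si](CC)(CC)CC | intermediate
22 | (1(10)Z,2S,4E,6R,7S,8R)-2-[(tert-butyldimethylsilyl)oxy]-8-[(triethylsilyl)oxy]germacra-1(10),4,11(13)-trien-12,6-olide | C=C1C(=O)O[C@@H]2/C=C(\C)C[C@H](O[Si](C)(C)C(C)(C)C)/C=C(/C)C[C@@H](O[Si](CC)(CC)CC)[C@@H]12 | intermediate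
23 | (E)-but-2-enal (crotonaldehyde) | C/C=C/C=O | starting material
24 | 2,3-dibromobutanal (not isolated) | CC(Br)C(Br)C=O | intermediate
25 | (Z)-2-bromobut-2-enal | C/C=C(\Br)C=O | intermediate
26 | (Z)-2-bromobut-2-en-1-ol | C/C=C(\Br)CO | intermediate
27 | (Z)-[(2-bromobut-2-en-1-yl)oxy](tert-butyl)dimethylsilane | C/C=C(\Br)CO[Si](C)(C)C(C)(C)C | intermediate
28 | formaldehyde (from paraformaldehyde) | C=O | starting material
29 | alkenyllithium from 27 (not isolated) | C/C=C(\[Li])CO[Si](C)(C)C(C)(C)C | intermediate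
30 | (E)-2-{[(tert-butyldimethylsilyl)oxy]methyl}but-2-en-1-ol | C/C=C(\CO)CO[Si](C)(C)C(C)(C)C | intermediate
31 | [(2R,3R)-2-{[(tert-butyldimethylsilyl)oxy]methyl}-3-methyloxiran-2-yl]methanol | OC[C@]1(CO[Si](C)(C)C(C)(C)C)O[C@@H]1C | intermediate
32 | (2R,3R)-2-{[(tert-butyldimethylsilyl)oxy]methyl}-3-methyloxirane-2-carboxylic acid | OC(=O)[C@]1(CO[Si](C)(C)C(C)(C)C)O[C@@H]1C | intermediate
33 | (1(10)Z,2S,4E,6R,7R,8R)-2-[(tert-butyldimethylsilyl)oxy]-8-hydroxygermacra-1(10),4,11(13)-trien-12,6-olide | C=C1C(=O)O[C@@H]2/C=C(\C)C[C@H](O[Si](C)(C)C(C)(C)C)/C=C(/C)C[C@@H](O)[C@@H]12 | intermediate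
34 | (2R,3R)-2-{[(tert-butyldimethylsilyl)oxy]methyl}-3-methyloxirane-2-carboxylic 2,4,6-trichlorobenzoic anhydride (not isolated) | O=C(OC(=O)c1c(Cl)cc(Cl)cc1Cl)[C@]1(CO[Si](C)(C)C(C)(C)C)O[C@@H]1C | intermediate
35 | (1(10)Z,2S,4E,6R,7R,8R)-2-[(tert-butyldimethylsilyl)oxy]germacra-1(10),4,11(13)-trien-12,6-olid-8-yl (2R,3R)-2-{[(tert-butyldimethylsilyl)oxy]methyl}-3-methyloxirane-2-carboxylate | C=C1C(=O)O[C@@H]2/C=C(\C)C[C@H](O[Si](C)(C)C(C)(C)C)/C=C(/C)C[C@@H](OC(=O)[C@]3(CO[Si](C)(C)C(C)(C)C)O[C@@H]3C)[C@@H]12 | intermediate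
36 | (1(10)Z,2S,4E,6R,7R,8R)-2-hydroxygermacra-1(10),4,11(13)-trien-12,6-olid-8-yl (2R,3R)-2-(hydroxymethyl)-3-methyloxirane-2-carboxylate | C=C1C(=O)O[C@@H]2/C=C(\C)C[C@H](O)/C=C(/C)C[C@@H](OC(=O)[C@]3(CO)O[C@@H]3C)[C@@H]12 | target

**Step count**
Total step count: 23.
Longest linear sequence: 15 steps (steps 1, 3–7, 9–14, 21–23, from but-2-yn-1-ol). The epoxide branch (step 8) and the side-chain branch (steps 15–20) join at steps 9 and 22.

**Three steps most likely to fail, with fallbacks**

Step 14 (the new ring closure). The catalytic turnover at high dilution, the competition between ligand control and the bias of the C8 centre, and the 6,7-anti selectivity are all untested on this substrate. The fallback uses known chemistry and gives up catalysis and catalyst control. It sets out from 19, which is added slowly to an excess of CrCl2 (8 equiv, THF/DMF, 0.002 M, rt), a stoichiometric, substrate-controlled Nozaki–Hiyama–Kishi/Barbier macrocyclisation of the kind already used to close germacranolide rings from 1(10)Z precursors. Aqueous work-up gives the open hydroxy ester methyl (1(10)Z,2S,4E,6R,7S,8R)-2-[(tert-butyldimethylsilyl)oxy]-6-hydroxy-8-[(triethylsilyl)oxy]germacra-1(10),4,11(13)-trien-12-oate F1, which is separated from any diastereomer and lactonised on its own with catalytic camphorsulfonic acid in CH2Cl2. It comes back to the route at 22.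

Step 12 (Morita–Baylis–Hillman reaction on the dialdehyde). The reaction takes days, and during that time the amine can move the C8 silyl group to the new hydroxyl, epimerise C8 or isomerise the enal. The fallback replaces amine catalysis by a preformed acrylate α-anion equivalent. It sets out from 16: methyl propiolate is hydroaluminated with iBu2AlH and N-methylmorpholine N-oxide (THF, 0 °C) to [1-(methoxycarbonyl)ethenyl]bis(2-methylpropyl)aluminium F2, and 1.05 equiv of it is added to 16 at −78 °C, where the α-silyloxy aldehyde reacts ahead of the conjugated, β,β-disubstituted enal. Work-up gives the same adduct, so the fallback comes back at 18.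

Step 9 (fragment union). The Z-γ-silyloxy alkenyllithium 13 can undergo 1,4 O→C silyl migration, and BF3 can damage the silyl ethers or the epoxide. The fallback avoids any organolithium. It sets out from 10 and 12 and joins them by nickel-catalysed reductive cross-electrophile coupling (NiI2 10 mol %, 4,4′-di-tert-butyl-2,2′-bipyridine, NaI, Et3N·HCl, zinc powder, DMPU, rt). Iodide opens 12 in the flask to (S)-1-iodo-3-[(triethylsilyl)oxy]propan-2-ol F3, and the nickel catalyst couples its primary carbon with the alkenyl iodide with retention of the Z geometry. It comes back at 14.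

**Further compounds**
F1 | step 14 | methyl (1(10)Z,2S,4E,6R,7S,8R)-2-[(tert-butyldimethylsilyl)oxy]-6-hydroxy-8-[(triethylsilyl)oxy]germacra-1(10),4,11(13)-trien-12-oate | C=C(C(=O)OC)[C@H]1[C@H](O)/C=C(\C)C[C@H](O[Si](C)(C)C(C)(C)C)/C=C(/C)C[C@H]1O[Si](CC)(CC)CC
F2 | step 12 | [1-(methoxycarbonyl)ethenyl]bis(2-methylpropyl)aluminium | C=C(C(=O)OC)[Al](CC(C)C)CC(C)C
F3 | step 9 | (S)-1-iodo-3-[(triethylsilyl)oxy]propan-2-ol | CC[Si](CC)(CC)OC[C@H](O)CI
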